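Readings and results are simulated with constants of no real substance, noise included.

Left-handed substrate goes faster than its mirror image: in the summer run at 8.00 h it stands at 5.9% of the two together charged, right-handed substrate at 20.2%.

| flask | left-handed substrate | right-handed substrate | partner | precatalyst | remark | time |
|---|---|---|---|---|---|---|
| dusk | 0.20 M | 0.20 M | 0.40 M | 10 mM | run made earlier |  |
| summer | 0.20 M | 0.20 M | 0.90 M | 10 mM | run made earlier |  |
| flask | 0.20 M | 0.20 M | 0.600 M | 10 mM |  | 10 h |

| run | time / h | left-handed substrate / % | right-handed substrate / % |
|---|---|---|---|
| dusk | 1.00 | 48.4 | 48.3 |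
| dusk | 3.00 | 39.7 | 45.2 |
| dusk | 5.00 | 33.7 | 41.9 |
| dusk | 8.00 | 26.2 | 38.1 |
| summer | 0.667 | 44.9 | 47.3 |
| summer | 1.33 | 38.6 | 45.3 |
| summer | 3.00 | 25.6 | 37.1 |
| summer | 8.00 | 5.9 | 20.2 |

(standard deviation of a reading: 0.5 percentage points)

- free catalyst is single-handed; left-handed substrate and right-handed substrate are mirror images of each other, charged as a racemate, each of them at the stated concentration
- an excess is the difference of the two amounts in percent of their sum
- an excess is below zero if the other one leads

* part of the left-handed substrate and right-handed substrate charged together that has reacted at 10 h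
* excess of left-handed product over right-handed product in the product at 10 h
* excess of right-handed substrate over left-handed substrate among what is left of the two at 10 h

Let f be what is left of a substrate as a fraction of its own charge, so f_L is c(left-handed substrate) over its charge and f_R the same for right-handed substrate. If each substrate is used at a rate proportional to its own concentration, with one common factor, whatever catalyst and partner do, and the two constants of proportion stand in a fixed ratio s, then dividing one rate by the other cancels that factor, and integration leaves

s = ln f_L / ln f_R.

This s is the selectivity factor 2.36, read from the summer run at 8.00 h. The dusk run reads 2.38, with partner at 0.40 M against 0.90 M, so we carry s to this flask and need one more thing, how far left-handed substrate gets.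

For that we make a rough estimate of our own. We interpolate −ln f_L linearly in partner between the two runs at 8.00 h, from 0.646 to 2.14, and stretch it in proportion to time up to 10 h:

−ln f_L = 1.55, so f_L = 21.2% and f_R = 51.8%

This gives c = 63.5%, eP = 24.1% and eS = 42.0%.

The forecast, reasoning that “ln(50/%) for left-handed over that for right-handed gives s ≈ 2.35 in both runs”, says c = 61.8%, eP = 24.6% and eS = 39.8%, a conversion lower than ours.

The flask gives c = 61.1%, eP = 27.0% and eS = 39.2%, so the forecast held.

    free catalyst + left-handed substrate ⇌ catalyst intermediate A (K = 18.9 L mol⁻¹, k = 8.66 L mol⁻¹ min⁻¹)
    free catalyst + right-handed substrate ⇌ catalyst intermediate B (K = 20.4 L mol⁻¹, k = 2.96 L mol⁻¹ min⁻¹)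
    partner + catalyst intermediate A → free catalyst + left-handed product (k = 0.248 L mol⁻¹ min⁻¹)
    partner + catalyst intermediate B → free catalyst + right-handed product (k = 0.0979 L mol⁻¹ min⁻¹)
    partner ⇌ dormant form (K = 0.388, k = 0.00215 min⁻¹)
    partner + precatalyst → free catalyst + spent reagent (k = 0.0372 L mol⁻¹ min⁻¹)
    partner → decomposition product (k = 9.40 × 10⁻⁶ min⁻¹)

What the flask has that s does not show is the catalyst round: at 10.0 h catalyst intermediate A holds 21.5% of the catalyst charged and catalyst intermediate B 51.4%, yet the binding of left-handed substrate relaxes with a half-life of 0.777 min, short against 10 h, and its backward turnover is 84% of the forward one. In this flask f_L = 24% then gives f_R = 54.6% by s, and the flask holds 54%.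

The neighbour charged with 0.017 M of precatalyst reaches f_L = 7.7%, for which s gives f_R = 33.7%; the computed neighbour holds 33%, with eS = 61.9%.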